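Take logarithms first, I told myself, since the earlier runs differ in their partner charge and on a logarithmic scale two runs make a line.

in all of them: substrate 27 mM

|  | partner | remark | time |
|---|---|---|---|
| autumn | 34 mM | run made earlier |  |
| summer | 140 mM | run made earlier |  |
| Wednesday's | 67.5 mM |  | 2.0 min |
| Sunday's | 67.5 mM |  | 3.0 min |

| run | time / s | target / % |
|---|---|---|
| autumn | 25.0 | 10.3 |
| autumn | 50.0 | 23.0 |
| autumn | 80.0 | 35.6 |
| autumn | 90.0 | 39.8 |
| summer | 25.0 | 15.9 |
| summer | 50.0 | 31.8 |
| summer | 80.0 | 46.0 |
| summer | 90.0 | 49.1 |

(standard deviation of a reading: 0.5 percentage points)

- which one finishes higher in amount of target, in percent of the substrate charged ("neither" within 2 percentage points) (Wednesday's / Sunday's / neither)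
- amount of target at the end, in percent of the substrate charged, Wednesday's
- amount of target at the end, in percent of the substrate charged, Sunday's



From the last reading of each run, at 90.0 s, I read an apparent pseudo-first-order constant k, the negative logarithm of the fraction of substrate not found as target, divided by the time: 0.00564 /s for the autumn run and 0.00750 /s for the summer run. Dividing the logarithm of their ratio by that of the partner ratio gave the slope n, a weak partner order of 0.202, and following that line to 67.5 mM gave k at the new charge, 0.00648 /s, which serves both new flasks, as they share their charges.

Two settings could be turned. Moving the partner of the autumn run to 67.5 mM at 90.0 s took target, in my hand reckoning, from the 39.8% read there to 44.2%. Moving its time to 2.0 min with its own k gave 49.2%, a larger step than the partner gave. Turning both, I reckoned 54.0% for Wednesday's and 68.8% for Sunday's, so I put Sunday's higher, by more than the margin.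

The forecast said Sunday's, with 53% and 64%, the second below mine, on the grounds “I therefore shade the estimates down, especially the later one.”

The flasks gave 56.2% for Wednesday's and 69.6% for Sunday's, so Sunday's finished higher, and the autumn run gave 46.3% with its partner alone moved to 67.5 mM and 48.6% with its time alone moved to 2.0 min.

    substrate → intermediate A (k = 0.00850 /s)
    intermediate A → intermediate B (k = 0.0120 /s)
    partner + intermediate B ⇌ intermediate C (K = 16.0 /M, k = 0.170 /M/s)
    partner + intermediate A → target (k = 2.30 /M/s)
    intermediate C ⇌ intermediate D (K = 0.550, k = 0.00780 /s)
    substrate + intermediate C → side product (k = 4.30 /M/s)
    intermediate B → decomposed reagent (k = 0.00510 /s)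

In Wednesday's, substrate's passing into intermediate A, counted by itself, had a half-life of 1.4 min, much longer than the 4.46 s of intermediate A by its step to target alone with partner as charged, and on these two times I call the first step the rate-limiting step on the way to target in that flask. Intermediate A stood at 2.41% at the end of Wednesday's, and the first step holds no partner in its equation. For a neighbouring flask, Sunday's stopped at 50 s, my 0.00648 /s gave 27.7% of target, and that flask held 28.4%.

The earlier runs and the new flask were generated by integration with made-up constants; scatter was added.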